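Reciprocal molarity per minute is the unit of the constant wanted first: multiplied by a charge and a time, it leaves a pure number.

| setting | noon | midnight | winter | oak | maple | birch |
|---|---|---|---|---|---|---|
| J | 0.56 M | 0.88 M | 0.40 M | 0.40 M | 0.40 M | 0.40 M |
| E | 0.40 M | 0.40 M | 0.20 M | 0.400 M | 0.400 M | 0.400 M |
| remark | run made earlier | run made earlier | run made earlier |  |  |  |
| time |  |  |  | 50 min | 60 min | 72 min |

| run | time / min | X / % | Q / % | D / % | J / % |
|---|---|---|---|---|---|
| noon | 10.0 | 10.9 | 0.5 | 0.8 | 89.4 |
| noon | 20.0 | 18.4 | 0 | 0 | 81.3 |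
| noon | 30.0 | 25.2 | 1.2 | 0 | 74.2 |
| noon | 40.0 | 31.5 | 0 | 0 | 68.7 |
| noon | 50.0 | 36.4 | 1.0 | 1.4 | 61.8 |
| midnight | 4.00 | 3.8 | 1.6 | 0 | 96.4 |
| midnight | 12.0 | 12.6 | 2.0 | 0 | 87.4 |
| midnight | 25.0 | 21.6 | 0.6 | 0.3 | 77.0 |
| midnight | 40.0 | 27.4 | 1.2 | 1.4 | 71.6 |
| midnight | 50.0 | 29.8 | 0.3 | 0.5 | 69.0 |
| winter | 4.00 | 2.7 | 0 | 0.6 | 95.6 |
| winter | 8.00 | 5.7 | 0.8 | 0.3 | 94.4 |
| winter | 15.0 | 7.6 | 0 | 0 | 90.4 |
| winter | 25.0 | 13.3 | 2.4 | 0.4 | 87.2 |
| winter | 50.0 | 22.2 | 0.2 | 1.1 | 77.5 |

(standard deviation of a reading: 1 percentage point)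

- in percentages every species weighs as the J in it: one L counts as two
- the numbers in the tables scatter with a standard deviation of 1 percentage point
- candidate steps: J <-> Q; J + E <-> X; E + Q -> D; 2 Q -> L

- which of these there is most of at the end, counted by the J in it, oak (J / X / D / Q)
- which of these there is most of at the end, counted by the J in it, maple (J / X / D / Q)
- which of these there is most of at the end, counted by the J in it, birch (J / X / D / Q)
- how much there is at the end of the one of these that leads, in percent of the J charged: oak
- how much there is at the end of the one of these that leads, in percent of the J charged: maple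
- how much there is at the end of the one of these that leads, in percent of the J charged: birch

In oak, maple and birch, J and E are charged equally. If J + E → X carries these flasks, J and E stay equal, and it pays to follow the fraction f of J left rather than the fraction made. Then f is the reciprocal of one plus N, where N = kct, with k the forward constant, c the common charge and t the time. This N, a second-order Damköhler number, is in words the X made per J left, so J leads while N stays below one.

The last X reading of the noon run, 36.4% at 50.0 min, put into the integrated rate law for unequal charges, gives k = 0.0325 M⁻¹ min⁻¹ as a reading. My reckoning then gives N = 0.650 for oak, 0.780 for maple and 0.936 for birch, and so f = 60.6%, 56.2% and 51.7%.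

Is one number enough? J and X together make 98.2% in that noon reading, which leaves little room for Q, D and L. The midnight run's last X reading gives k = 0.0297 M⁻¹ min⁻¹, lower than the noon value, but each value rests on a single reading with a scatter of 1 percentage point, so I read nothing about the way back, which N omits, from that gap. Birch, with the N closest to one, is the flask to watch.

The forecast gives 60%, 56% and 52% of J, reasoning that “J therefore still leads in all three”.

The flasks give J leading, with 60.6% in oak, 56.3% in maple and 51.9% in birch. Birch holds 46.3% X, 1.10% D and 0.736% Q, and the step to D makes no visible difference to J there.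

    J ⇌ Q (K = 0.890, k = 6.10 × 10⁻⁶ s⁻¹)
    J + E ⇌ X (K = 49.0 M⁻¹, k = 5.30 × 10⁻⁴ M⁻¹ s⁻¹)
    E + Q → D (k = 0.00180 M⁻¹ s⁻¹)
    2 Q → L (k = 4.50 × 10⁻⁴ M⁻¹ s⁻¹)

Leave maple until 1.5 h and N becomes 1.17, above one, so f = 46.1% and X should lead. X does lead that flask, with 51.3% against 46.5% of J.

All runs are calculated for substances that don't exist.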